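**Retrosynthetic overview**
- The C6 isobutyrate comes from the C6 alcohol; the C6 configuration is corrected by oxidation and Luche reduction after ring closure.
- Key disconnection C6–C7: SmI2 ketyl-radical 6-exo cyclisation of a C6 aldehyde onto the β-carbon of a C8-linked α-(acetoxymethyl)butenolide; loss of acetate unveils the α-methylene lactone.
- C8–C9: vinylogous Mukaiyama aldol of a 2-silyloxyfuran (from α-methylene-γ-butyrolactone) with an α-quaternary aldehyde.
- C5–C10 (tertiary/quaternary pair): enantioselective ester-enolate Claisen rearrangement of the ester from isoprene monoepoxide and 3-methylbut-3-enoic acid; C15–O by late SeO2 oxidation.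
- Ring order: the γ-butenolide is carried from the start; the cyclohexane is closed last, onto it, in the radical step.

Locants in the text follow elemane numbering: C10 quaternary; C5 CH bearing the isopropenyl unit; C6 CH–O-isobutyryl; C7/C8 ring fusion (C8–O lactone); C9 CH–OAc; C11=C13 exocyclic methylene; C12 lactone C=O; C15 CH2OAc.
Assumption: the facial sense of the two chiral boron reagents (steps 2 and 8) follows their published models; if either proves opposite, its enantiomer is used.

**Route**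

Step 1
Reactants: 1 2-methyl-2-vinyloxirane (isoprene monoepoxide, racemic); 2 3-methylbut-3-enoic acid
Product: 3 (2E)-4-hydroxy-3-methylbut-2-en-1-yl 3-methylbut-3-enoate
Conditions: Pd(PPh3)4 (2 mol %), THF, 0 °C → rt
Reagents that add atoms: none
Why: Tsuji–Trost-type Pd(0) 1,4-opening of the vinyl epoxide, in which the π-allyl alkoxide deprotonates the acid and the carboxylate attacks the unsubstituted allyl terminus, the syn π-allyl giving the E alkene (no stereocentre formed).

Step 2
Reactants: 3 (2E)-4-hydroxy-3-methylbut-2-en-1-yl 3-methylbut-3-enoate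
Product: 6 (3S,4S)-4-ethenyl-4-methyl-3-(prop-1-en-2-yl)oxolan-2-one, via TMS ether 4 (not isolated), via hydroxy acid 5 (not isolated)
Conditions: TMSCl, Et3N, toluene, 0 °C; then (R,R)-B-bromodiazaborolidine [from (1R,2R)-N,N′-bis(3,5-bis(trifluoromethyl)benzenesulfonyl)-1,2-diphenylethane-1,2-diamine and BBr3] (1.2 equiv), Et3N, toluene–hexane, −78 °C → rt; then 1 M HCl, THF, rt
Reagents that add atoms: none
Why: Enantioselective boron ester-enolate Ireland–Claisen rearrangement, in which Et3N in toluene–hexane gives the E(O) dienolate and the chair [3,3] transition state with the E alkene places isopropenyl (C5) cis to methyl and trans to vinyl (C10), the C2-symmetric boron ligand fixing both centres as (3S,4S); acid then frees the hydroxy acid, which lactonises.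

Step 3
Reactants: 6 (3S,4S)-4-ethenyl-4-methyl-3-(prop-1-en-2-yl)oxolan-2-one
Product: 7 (2S,3S)-3-(hydroxymethyl)-3-methyl-2-(prop-1-en-2-yl)-1-(pyrrolidin-1-yl)pent-4-en-1-one
Conditions: pyrrolidine, AlMe3, CH2Cl2, 0 °C → rt
Reagents that add atoms: pyrrolidine C1CCNC1
Why: Aluminium-amide aminolysis of the lactone is non-basic, so the epimerisable C5–H is untouched, and the tertiary amide resists relactonisation while masking C6 as a latent aldehyde.

Step 4
Reactants: 7 (2S,3S)-3-(hydroxymethyl)-3-methyl-2-(prop-1-en-2-yl)-1-(pyrrolidin-1-yl)pent-4-en-1-one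
Product: 8 (2S,3S)-2-ethenyl-2-methyl-4-oxo-3-(prop-1-en-2-yl)-4-(pyrrolidin-1-yl)butanal
Conditions: Dess–Martin periodinane, NaHCO3, CH2Cl2, 0 °C → rt
Reagents that add atoms: none
Why: Dess–Martin oxidation of the neopentyl primary alcohol gives an α-quaternary aldehyde that cannot epimerise.

Step 5
Reactants: 9 3-methylideneoxolan-2-one (α-methylene-γ-butyrolactone, tulipalin A)
Product: 11 3-(bromomethyl)furan-2(5H)-one, via dibromide 10 (not isolated)
Conditions: Br2, CH2Cl2, 0 °C; then Et3N, 0 °C → rt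
Reagents that add atoms: bromine BrBr
Why: Bromination of the exocyclic alkene followed by E2 loss of HBr into the ring (bromination–dehydrobromination) gives the conjugated butenolide bearing a primary allylic bromide.

Step 6
Reactants: 11 3-(bromomethyl)furan-2(5H)-one
Product: 12 3-(hydroxymethyl)furan-2(5H)-one
Conditions: CaCO3, H2O–1,4-dioxane (1:1), 80 °C
Reagents that add atoms: water O
Why: SN2 hydrolysis of the primary allylic bromide under carbonate-buffered, near-neutral conditions that leave the lactone closed.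

Step 7
Reactants: 12 3-(hydroxymethyl)furan-2(5H)-one
Product: 13 trimethyl[(3-{[(trimethylsilyl)oxy]methyl}furan-2-yl)oxy]silane
Conditions: TMSOTf (2.2 equiv), Et3N (2.5 equiv), Et2O, 0 °C; filtered and used directly
Reagents that add atoms: trimethylsilyl trifluoromethanesulfonate C[Si](C)(C)OS(=O)(=O)C(F)(F)F
Why: O-silylation of the alcohol and soft γ-enolisation/O-silylation of the butenolide give the aromatic 2-silyloxyfuran (silyl dienol ether), whose silyl ether side chain is a poor nucleofuge under Lewis acid.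

Step 8
Reactants: 8 (2S,3S)-2-ethenyl-2-methyl-4-oxo-3-(prop-1-en-2-yl)-4-(pyrrolidin-1-yl)butanal; 13 trimethyl[(3-{[(trimethylsilyl)oxy]methyl}furan-2-yl)oxy]silane
Product: 15 (2S,3S)-3-{(S)-hydroxy[(2S)-4-(hydroxymethyl)-5-oxo-2,5-dihydrofuran-2-yl]methyl}-3-methyl-2-(prop-1-en-2-yl)-1-(pyrrolidin-1-yl)pent-4-en-1-one, via bis-TMS ether 14 (not isolated)
Conditions: (S)-N-Ts-tryptophan-derived B-phenyl-oxazaborolidinone (1.0 equiv), EtCN, −78 °C; aq. NaHCO3; then citric acid, MeOH, 0 °C
Reagents that add atoms: none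
Why: Vinylogous Mukaiyama aldol reaction, in which γ-attack of the silyloxyfuran through an open transition state gives the threo (8S,9S) adduct typical of Lewis-acid furan aldols, with the Re face of the aldehyde chosen by Felkin–Anh bias (C5 branch anti, methyl inside) reinforced by the chiral oxazaborolidinone.

Step 9
Reactants: 15 (the diol from step 8)
Product: 16 (2S,3S)-3-{(S)-hydroxy[(2S)-4-(hydroxymethyl)-5-oxo-2,5-dihydrofuran-2-yl]methyl}-2-(3-hydroxyprop-1-en-2-yl)-3-methyl-1-(pyrrolidin-1-yl)pent-4-en-1-one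
Conditions: SeO2 (0.5 equiv), t-BuOOH (3 equiv), CH2Cl2, 0 °C → rt
Reagents that add atoms: selenium dioxide O=[Se]=O (oxygen-transfer catalyst); tert-butyl hydroperoxide CC(C)(C)OO (terminal oxygen source)
Why: SeO2/t-BuOOH allylic oxidation (ene then [2,3] shift) attacks the methyl of the only electron-rich 1,1-disubstituted alkene, since the butenolide is electron-poor and the vinyl group has no allylic hydrogen.

Step 10
Reactants: 16 (the triol from step 9)
Product: 17 (2S,3S)-3-{(S)-(acetyloxy)[(2S)-4-[(acetyloxy)methyl]-5-oxo-2,5-dihydrofuran-2-yl]methyl}-2-[3-(acetyloxy)prop-1-en-2-yl]-3-methyl-1-(pyrrolidin-1-yl)pent-4-en-1-one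
Conditions: Ac2O, pyridine, DMAP (cat.), CH2Cl2, 0 °C → rt
Reagents that add atoms: acetic anhydride CC(=O)OC(C)=O
Why: DMAP-catalysed acetylation of all three hydroxyls installs both acetates of the target and turns C13–O into the leaving group needed in the ring closure.

Step 11
Reactants: 17 (the triacetate amide from step 10)
Product: 18 (2S,3S)-3-{(S)-(acetyloxy)[(2S)-4-[(acetyloxy)methyl]-5-oxo-2,5-dihydrofuran-2-yl]methyl}-2-[3-(acetyloxy)prop-1-en-2-yl]-3-methylpent-4-enal
Conditions: Cp2Zr(H)Cl (1.5 equiv), THF, rt, 15 min; then H2O/silica gel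
Reagents that add atoms: none
Why: Schwartz-reagent reduction of the tertiary amide stops at the aldehyde through a stable zirconated hemiaminal, is faster than attack on esters or the hindered alkenes, and is neutral so C5 stays intact.

Step 12
Reactants: 18 (the aldehyde from step 11)
Product: 19 2-[(3aS,4R,5S,6S,7S,7aS)-7-(acetyloxy)-6-ethenyl-4-hydroxy-6-methyl-3-methylidene-2-oxooctahydro-1-benzofuran-5-yl]prop-2-en-1-yl acetate (6-epi alcohol, OH trans to C11)
Conditions: SmI2 (2.2–2.5 equiv), t-BuOH (2 equiv), THF, −78 → −30 °C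
Reagents that add atoms: none
Why: Proposed new method: SmI2 reduces the aldehyde to a ketyl radical that cyclises 6-exo-trig onto the butenolide β-carbon C7 from the face carrying the C8 tether (cis-fused lactone, 7S), and a second electron gives a samarium enolate that expels the C13 acetate (E1cB) to form the α-methylene lactone; the chair transition state places the bulky O–Sm equatorial and anti to C11, so the 6R alcohol is expected, and the closest known reactions are SmI2 ketyl–enoate cyclisations onto unsaturated lactones and β-elimination from samarium enolates.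

Step 13
Reactants: 19 (the 6-epi alcohol from step 12)
Product: 20 2-[(3aR,5S,6S,7S,7aS)-7-(acetyloxy)-6-ethenyl-6-methyl-3-methylidene-2,4-dioxooctahydro-1-benzofuran-5-yl]prop-2-en-1-yl acetate
Conditions: Dess–Martin periodinane, NaHCO3, CH2Cl2, 0 °C
Reagents that add atoms: none
Why: Buffered Dess–Martin oxidation erases the wrongly set C6 centre without base or acid that could move the exocyclic alkene into conjugation; both C6 epimers from step 12 converge here.

Step 14
Reactants: 20 (the ketone from step 13)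
Product: 21 2-[(3aS,4S,5S,6S,7S,7aS)-7-(acetyloxy)-6-ethenyl-4-hydroxy-6-methyl-3-methylidene-2-oxooctahydro-1-benzofuran-5-yl]prop-2-en-1-yl acetate
Conditions: NaBH4, CeCl3·7H2O, MeOH, −78 °C; AcOH quench at −78 °C
Reagents that add atoms: none
Why: Luche reduction delivers hydride 1,2-selectively from the α face, because the C5 isopropenyl unit, C7–C11 and the C10 methyl all lie on the β face, giving the 6β (4S) alcohol while sparing the α-methylene lactone.

Step 15
Reactants: 21 (the 6β alcohol from step 14)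
Product: 22 (3aS,4S,5S,6S,7S,7aS)-7-(acetyloxy)-5-[3-(acetyloxy)prop-1-en-2-yl]-6-ethenyl-6-methyl-3-methylidene-2-oxooctahydro-1-benzofuran-4-yl 2-methylpropanoate (CNP0500052.1)
Conditions: i-PrCOCl, pyridine, DMAP (cat.), CH2Cl2, 0 °C → rt
Reagents that add atoms: 2-methylpropanoyl chloride CC(C)C(Cl)=O
Why: DMAP-catalysed acylation of the secondary alcohol with the acid chloride completes the target without touching any stereocentre.

**Compound list**

1 | 2-methyl-2-vinyloxirane (racemic) | C=CC1(C)CO1 | starting material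
2 | 3-methylbut-3-enoic acid | C=C(C)CC(=O)O | starting material
3 | (2E)-4-hydroxy-3-methylbut-2-en-1-yl 3-methylbut-3-enoate | OC/C(C)=C/COC(=O)CC(C)=C | intermediate
4 | (2E)-3-methyl-4-[(trimethylsilyl)oxy]but-2-en-1-yl 3-methylbut-3-enoate | C[Si](C)(C)OC/C(C)=C/COC(=O)CC(C)=C | intermediate (not isolated)
5 | (2S,3S)-3-(hydroxymethyl)-3-methyl-2-(prop-1-en-2-yl)pent-4-enoic acid | C=C[C@](C)(CO)[C@@H](C(=O)O)C(C)=C | intermediate (not isolated)
6 | (3S,4S)-4-ethenyl-4-methyl-3-(prop-1-en-2-yl)oxolan-2-one | C=C[C@]1(C)COC(=O)[C@H]1C(C)=C | intermediate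
7 | (2S,3S)-3-(hydroxymethyl)-3-methyl-2-(prop-1-en-2-yl)-1-(pyrrolidin-1-yl)pent-4-en-1-one | C=C[C@](C)(CO)[C@@H](C(=O)N1CCCC1)C(C)=C | intermediate
8 | (2S,3S)-2-ethenyl-2-methyl-4-oxo-3-(prop-1-en-2-yl)-4-(pyrrolidin-1-yl)butanal | C=C[C@](C)(C=O)[C@@H](C(=O)N1CCCC1)C(C)=C | intermediate
9 | 3-methylideneoxolan-2-one (tulipalin A) | C=C1CCOC1=O | starting material
10 | 3-bromo-3-(bromomethyl)oxolan-2-one (racemic) | BrCC1(Br)CCOC1=O | intermediate (not isolated)
11 | 3-(bromomethyl)furan-2(5H)-one | BrCC1=CCOC1=O | intermediate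
12 | 3-(hydroxymethyl)furan-2(5H)-one | OCC1=CCOC1=O | intermediate
13 | trimethyl[(3-{[(trimethylsilyl)oxy]methyl}furan-2-yl)oxy]silane | C[Si](C)(C)OCc1ccoc1O[Si](C)(C)C | intermediate
14 | (2S,3S)-3-methyl-3-{(S)-[(2S)-5-oxo-4-{[(trimethylsilyl)oxy]methyl}-2,5-dihydrofuran-2-yl][(trimethylsilyl)oxy]methyl}-2-(prop-1-en-2-yl)-1-(pyrrolidin-1-yl)pent-4-en-1-one | C=C[C@](C)([C@H](O[Si](C)(C)C)[C@H]1OC(=O)C(CO[Si](C)(C)C)=C1)[C@@H](C(=O)N1CCCC1)C(C)=C | intermediate (not isolated)
15 | (2S,3S)-3-{(S)-hydroxy[(2S)-4-(hydroxymethyl)-5-oxo-2,5-dihydrofuran-2-yl]methyl}-3-methyl-2-(prop-1-en-2-yl)-1-(pyrrolidin-1-yl)pent-4-en-1-one | C=C[C@](C)([C@H](O)[C@H]1OC(=O)C(CO)=C1)[C@@H](C(=O)N1CCCC1)C(C)=C | intermediate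
16 | (2S,3S)-3-{(S)-hydroxy[(2S)-4-(hydroxymethyl)-5-oxo-2,5-dihydrofuran-2-yl]methyl}-2-(3-hydroxyprop-1-en-2-yl)-3-methyl-1-(pyrrolidin-1-yl)pent-4-en-1-one | C=C[C@](C)([C@H](O)[C@H]1OC(=O)C(CO)=C1)[C@@H](C(=O)N1CCCC1)C(=C)CO | intermediate
17 | (2S,3S)-3-{(S)-(acetyloxy)[(2S)-4-[(acetyloxy)methyl]-5-oxo-2,5-dihydrofuran-2-yl]methyl}-2-[3-(acetyloxy)prop-1-en-2-yl]-3-methyl-1-(pyrrolidin-1-yl)pent-4-en-1-one | C=C[C@](C)([C@H](OC(C)=O)[C@H]1OC(=O)C(COC(C)=O)=C1)[C@@H](C(=O)N1CCCC1)C(=C)COC(C)=O | intermediate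
18 | (2S,3S)-3-{(S)-(acetyloxy)[(2S)-4-[(acetyloxy)methyl]-5-oxo-2,5-dihydrofuran-2-yl]methyl}-2-[3-(acetyloxy)prop-1-en-2-yl]-3-methylpent-4-enal | C=C[C@](C)([C@H](OC(C)=O)[C@H]1OC(=O)C(COC(C)=O)=C1)[C@@H](C=O)C(=C)COC(C)=O | intermediate
19 | 2-[(3aS,4R,5S,6S,7S,7aS)-7-(acetyloxy)-6-ethenyl-4-hydroxy-6-methyl-3-methylidene-2-oxooctahydro-1-benzofuran-5-yl]prop-2-en-1-yl acetate | C=C[C@]1(C)[C@H](OC(C)=O)[C@H]2OC(=O)C(=C)[C@H]2[C@H](O)[C@H]1C(=C)COC(C)=O | intermediate
20 | 2-[(3aR,5S,6S,7S,7aS)-7-(acetyloxy)-6-ethenyl-6-methyl-3-methylidene-2,4-dioxooctahydro-1-benzofuran-5-yl]prop-2-en-1-yl acetate | C=C[C@]1(C)[C@H](OC(C)=O)[C@H]2OC(=O)C(=C)[C@H]2C(=O)[C@H]1C(=C)COC(C)=O | intermediate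
21 | 2-[(3aS,4S,5S,6S,7S,7aS)-7-(acetyloxy)-6-ethenyl-4-hydroxy-6-methyl-3-methylidene-2-oxooctahydro-1-benzofuran-5-yl]prop-2-en-1-yl acetate | C=C[C@]1(C)[C@H](OC(C)=O)[C@H]2OC(=O)C(=C)[C@H]2[C@@H](O)[C@H]1C(=C)COC(C)=O | intermediate
22 | (3aS,4S,5S,6S,7S,7aS)-7-(acetyloxy)-5-[3-(acetyloxy)prop-1-en-2-yl]-6-ethenyl-6-methyl-3-methylidene-2-oxooctahydro-1-benzofuran-4-yl 2-methylpropanoate | C=C[C@]1(C)[C@H](OC(C)=O)[C@H]2OC(=O)C(=C)[C@H]2[C@@H](OC(=O)C(C)C)[C@H]1C(=C)COC(C)=O | target

**Count**
Total steps: 15. Longest linear sequence: 12 (steps 1–4, then 8–15); steps 5–7 make the furan partner in parallel.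

**Three steps most likely to fail**

Step 12 (ring closure). Risks are direct reduction of the γ-acetoxy butenolide or of the product acrylate by SmI2, and a slow 6-exo closure next to a quaternary carbon. The fallback sets out from 18 and comes back at 20. An N-heterocyclic-carbene-catalysed intramolecular Stetter reaction (bicyclic triazolium precatalyst 20 mol %, i-Pr2NEt, toluene, rt) adds the Breslow intermediate of the C6 aldehyde to C7 of the butenolide. The resulting enolate expels the C13 acetate, so ketone 20 forms directly and compound 19 and step 13 are skipped. This fallback makes no compound outside the list (entry F0).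

Step 8 (vinylogous aldol). Risks are the hindered neopentyl aldehyde, ionisation of the silyloxymethyl side chain of 13 under Lewis acid, and insufficient facial control at C9. The fallback sets out from 8 and comes back at 15. 3-Bromo-2-(triisopropylsilyloxy)furan (from 3-bromofuran-2(5H)-one, TIPSOTf, Et3N), which has no ionisable side chain, is added to 8 with BF3·OEt2 in CH2Cl2 at −78 °C. Work-up with HF·pyridine gives bromobutenolide F4. Stille coupling of F4 with (tributylstannyl)methanol (Pd(PPh3)4, dioxane, 80 °C) installs the C13 hydroxymethyl group and gives 15.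

Step 2 (enantioselective Claisen). Risks are modest enantioselectivity or slow rearrangement for a dienolate that must form a quaternary centre. The fallback sets out from 3 and comes back at 6. An ordinary Ireland–Claisen rearrangement (LDA 2.2 equiv, TMSCl, THF, −78 °C → rt; then 1 M HCl) gives racemic lactone F1 with the same relative configuration. AlMe3-mediated aminolysis of F1 with (S)-1-phenylethylamine gives the (2S,3S) hydroxy amide F2 and its (2R,3R) diastereomer F3, which are separated by chromatography or crystallisation. Heating F2 in 2 M H2SO4–dioxane at 80 °C relactonises it to enantiopure 6.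

**Further compounds**

F1 | step 2 | racemic (3S*,4S*)-4-ethenyl-4-methyl-3-(prop-1-en-2-yl)oxolan-2-one | C=C[C@]1(C)COC(=O)[C@H]1C(C)=C.C=C[C@@]1(C)COC(=O)[C@@H]1C(C)=C
F2 | step 2 | (2S,3S)-3-(hydroxymethyl)-3-methyl-N-[(1S)-1-phenylethyl]-2-(prop-1-en-2-yl)pent-4-enamide | C=C[C@](C)(CO)[C@@H](C(=O)N[C@@H](C)c1ccccc1)C(C)=C
F3 | step 2 | (2R,3R)-3-(hydroxymethyl)-3-methyl-N-[(1S)-1-phenylethyl]-2-(prop-1-en-2-yl)pent-4-enamide | C=C[C@@](C)(CO)[C@H](C(=O)N[C@@H](C)c1ccccc1)C(C)=C
F4 | step 8 | (2S,3S)-3-{(S)-[(2S)-4-bromo-5-oxo-2,5-dihydrofuran-2-yl](hydroxy)methyl}-3-methyl-2-(prop-1-en-2-yl)-1-(pyrrolidin-1-yl)pent-4-en-1-one | C=C[C@](C)([C@H](O)[C@H]1OC(=O)C(Br)=C1)[C@@H](C(=O)N1CCCC1)C(C)=C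
F0 | step 12 | none | none
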